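**Retrosynthetic overview**
1. The last bond is C14'–C15' (carotenoid numbering, C19' is the lactone carbonyl), made by Stille coupling of a Z-ylidenebutenolide dienyl iodide with an epoxy pentaenyl C15' stannane.
2. The route rests on the trisubstituted C9'=C10' alkene of the five-membered lactone ring, whose C9' carries the ethylene tether to ring A. It is closed by ring-closing metathesis of a 2-substituted acrylate ester of a C11' vinyl carbinol, and the adjacent syn C11'/C12' oxygen pair is then spent in an anti-dehydration that gives the Z C11'=C12' alkene.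
3. The metathesis substrate is the ester of the ring A alpha-methylene acid (from (R)-alpha-ionone by 1,4-reduction, kinetic enol triflate, allylic oxidation and hydroxycarbonylation) with a syn C10'–C14' vinyl diol monosilyl ether (Brown gamma-alkoxyallylboration of (E)-3-iodo-2-methylpropenal).
4. The stannane comes from (4R,6R)-actinol by enol triflate carbonylation, Sharpless epoxidation, two Horner–Wadsworth–Emmons extensions and transfer of a stannylvinyl group.
5. Ring order: ring A and the end-group cyclohexane are bought in; the lactone is closed in step 11 and the oxirane, in an independent branch, in step 20.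

Key step: step 11

Remark: either enantiomeric syn C11'/C12' pair would serve, because both centers are erased in step 13; the (11'S,12'S) pair expected from (+)-Ipc2BOMe is carried so that each intermediate is a single diastereomer.
Remark: (R)-alpha-ionone, (4R,6R)-actinol, allyl 4-methoxybenzyl ether, triethyl 3-methyl-4-phosphonocrotonate, (E)-1,2-bis(tributylstannyl)ethene and propargyl alcohol are taken as purchased; polyenes from step 22 on are handled cold, in the dark and under argon.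

**Ring A acid**

Step 1
Reactants: 1 (R)-alpha-ionone
Product: 2 4-[(1R)-2,6,6-trimethylcyclohex-2-en-1-yl]butan-2-one
Conditions: H2 (1 atm), RhCl(PPh3)3 (5 mol %), benzene, rt
Reagents that add atoms: none
Why: Chemoselective homogeneous hydrogenation with RhCl(PPh3)3 should take the unhindered E-disubstituted enone alkene and leave the trisubstituted ring alkene and the C6' stereocenter untouched.

Step 2
Reactants: 2 4-[(1R)-2,6,6-trimethylcyclohex-2-en-1-yl]butan-2-one
Product: 4 4-[(1R)-2,6,6-trimethylcyclohex-2-en-1-yl]but-1-en-2-yl trifluoromethanesulfonate, via lithium enolate 3 (not isolated)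
Conditions: LiN(iPr)2, THF, −78 °C; PhNTf2, −78 °C → rt
Reagents that add atoms: N-phenylbis(trifluoromethanesulfonimide), O=S(=O)(N(c1ccccc1)S(=O)(=O)C(F)(F)F)C(F)(F)F
Why: Kinetic deprotonation of the methyl ketone at the methyl group and O-triflation of the enolate should give the 1-alken-2-yl triflate (enol triflate formation), the minor internal isomer being removed by chromatography.

Step 3
Reactants: 4 4-[(1R)-2,6,6-trimethylcyclohex-2-en-1-yl]but-1-en-2-yl trifluoromethanesulfonate
Product: 5 4-[(1R)-2,6,6-trimethyl-4-oxocyclohex-2-en-1-yl]but-1-en-2-yl trifluoromethanesulfonate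
Conditions: Mn(OAc)3·2H2O (10 mol %), t-BuOOH (5 equiv, in decane), 3 Å MS, EtOAc, rt
Reagents that add atoms: tert-butyl hydroperoxide, CC(C)(C)OO
Why: Radical allylic C–H oxidation should take the ring methylene next to the electron-rich trisubstituted alkene and give the enone, while the electron-poor enol triflate, which unlike an acrylate is no radical acceptor, and the C6' center are not engaged.

Step 4
Reactants: 5 4-[(1R)-2,6,6-trimethyl-4-oxocyclohex-2-en-1-yl]but-1-en-2-yl trifluoromethanesulfonate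
Product: 7 2-methylidene-4-[(1R)-2,6,6-trimethyl-4-oxocyclohex-2-en-1-yl]butanoic acid, via mixed anhydride 6 (not isolated)
Conditions: Pd(OAc)2 (5 mol %), PPh3 (10 mol %), CO (1 atm), KOAc (4 equiv), DMF, rt; aqueous citric acid work-up
Reagents that add atoms: carbon monoxide, [C-]#[O+]; potassium acetate, CC(=O)[O-].[K+]; water, O (acetate or water supplies the hydroxyl oxygen, depending on which carbonyl of 6 is hydrolysed)
Why: Oxidative addition of zerovalent palladium into the vinyl triflate, CO insertion and capture of the acyl complex by acetate give a mixed anhydride that water hydrolyses to the acrylic acid without strong base, so the gamma-position C6' of the enone is not at risk (palladium-catalysed hydroxycarbonylation).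

**C10'–C14' alcohol**

Step 5
Reactants: 8 prop-2-yn-1-ol
Product: 10 (2E)-3-iodo-2-methylprop-2-en-1-ol, via alkenylalane 9 (not isolated)
Conditions: AlMe3 (3 equiv), Cp2ZrCl2 (0.25 equiv), CH2Cl2, 0 °C → rt; I2, THF, −30 → 0 °C
Reagents that add atoms: trimethylaluminium, C[Al](C)C; iodine, II
Why: Zirconium-catalysed syn carboalumination places methyl on the internal and aluminium on the terminal alkyne carbon, and iodinolysis with retention should give the E vinyl iodide (Negishi carboalumination–iodination).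

Step 6
Reactants: 10 (2E)-3-iodo-2-methylprop-2-en-1-ol
Product: 11 (2E)-3-iodo-2-methylprop-2-enal
Conditions: MnO2 (excess), CH2Cl2, rt; filtered solution used directly
Reagents that add atoms: none
Why: Manganese dioxide oxidises the allylic alcohol to the enal without touching the vinyl iodide (allylic alcohol oxidation), and the volatile aldehyde is not isolated neat.

Step 7
Reactants: 12 allyl 4-methoxybenzyl ether; 11 (2E)-3-iodo-2-methylprop-2-enal
Product: 16 (1E,3S,4S)-1-iodo-4-[(4-methoxybenzyl)oxy]-2-methylhexa-1,5-dien-3-ol, via allyllithium 13 (not isolated), via allylborane 14 (not isolated), via borinate 15 (not isolated)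
Conditions: 12, s-BuLi, THF, −78 °C; (+)-Ipc2BOMe; BF3·OEt2; 11, −78 °C; NaOH, H2O2, 0 °C → rt
Reagents that add atoms: none
Why: The Z gamma-alkoxyallyl diisopinocampheylborane adds through a closed chair transition state, so its Z geometry gives the syn C11'/C12' pair and the isopinocampheyl groups from (+)-Ipc2BOMe should direct attack to the Re face of the aldehyde, setting both centers as S (Brown gamma-alkoxyallylboration).

Step 8
Reactants: 16 (1E,3S,4S)-1-iodo-4-[(4-methoxybenzyl)oxy]-2-methylhexa-1,5-dien-3-ol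
Product: 17 tert-butyl{[(1E,3S,4S)-1-iodo-4-[(4-methoxybenzyl)oxy]-2-methylhexa-1,5-dien-3-yl]oxy}dimethylsilane
Conditions: TBSOTf, 2,6-lutidine, CH2Cl2, −78 → 0 °C
Reagents that add atoms: tert-butyldimethylsilyl trifluoromethanesulfonate, CC(C)(C)[Si](C)(C)OS(=O)(=O)C(F)(F)F
Why: The silyl triflate with a hindered pyridine base silylates the crowded secondary allylic C12' alcohol (silyl ether formation).

Step 9
Reactants: 17 tert-butyl{[(1E,3S,4S)-1-iodo-4-[(4-methoxybenzyl)oxy]-2-methylhexa-1,5-dien-3-yl]oxy}dimethylsilane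
Product: 18 (3S,4S,5E)-4-[(tert-butyldimethylsilyl)oxy]-6-iodo-5-methylhexa-1,5-dien-3-ol
Conditions: DDQ, CH2Cl2/pH 7 buffer, 0 °C
Reagents that add atoms: none
Why: DDQ oxidises the electron-rich 4-methoxybenzyl ether to an oxocarbenium ion that water hydrolyses, which frees the C11' alcohol and leaves the silyl ether and the vinyl iodide intact (oxidative PMB cleavage).

**Esterification, key step and ylidenebutenolide**

Step 10
Reactants: 7 2-methylidene-4-[(1R)-2,6,6-trimethyl-4-oxocyclohex-2-en-1-yl]butanoic acid; 18 (3S,4S,5E)-4-[(tert-butyldimethylsilyl)oxy]-6-iodo-5-methylhexa-1,5-dien-3-ol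
Product: 19 (3S,4S,5E)-4-[(tert-butyldimethylsilyl)oxy]-6-iodo-5-methylhexa-1,5-dien-3-yl 2-methylidene-4-[(1R)-2,6,6-trimethyl-4-oxocyclohex-2-en-1-yl]butanoate
Conditions: DCC, DMAP (cat.), CH2Cl2, 0 °C → rt
Reagents that add atoms: none
Why: Carbodiimide activation and DMAP acyl transfer esterify the secondary allylic alcohol under near-neutral conditions that should not provoke 1,2-silyl migration (Steglich esterification).

Step 11
Reactants: 19 (3S,4S,5E)-4-[(tert-butyldimethylsilyl)oxy]-6-iodo-5-methylhexa-1,5-dien-3-yl 2-methylidene-4-[(1R)-2,6,6-trimethyl-4-oxocyclohex-2-en-1-yl]butanoate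
Product: 20 (5S)-5-[(1S,2E)-1-[(tert-butyldimethylsilyl)oxy]-3-iodo-2-methylprop-2-en-1-yl]-3-{2-[(1R)-2,6,6-trimethyl-4-oxocyclohex-2-en-1-yl]ethyl}furan-2(5H)-one
Conditions: second-generation Grubbs catalyst RuCl2(=CHPh)(PCy3)(H2IMes) (10 mol %), CH2Cl2 (0.005 M), reflux
Reagents that add atoms: none
Why: The ruthenium benzylidene should initiate at the monosubstituted C10' vinyl group, the new alkylidene then adds intramolecularly to the 1,1-disubstituted acrylate alkene in a [2+2] step, and cycloreversion of the metallacyclobutane releases the C9'=C10' alkene and a ruthenium methylidene that turns over with loss of ethene. The closest known reaction type is ring-closing metathesis of methacrylate and other 2-substituted acrylate esters of allylic alcohols to alpha-substituted butenolides. The lactone is closed as a five-membered ring by alkene metathesis, the new bond being the endocyclic C9'=C10' double bond, from the s-cis ester conformer. No stereocenter is formed, and C6', C11', C12' and the C13'=C14' geometry are not involved. The step needs chemoselectivity among four alkenes: the trisubstituted ring A enone alkene and the trisubstituted iodoalkene are too hindered and too electron-poor to enter the catalytic cycle, so only the vinyl/acrylate pair can react, and high dilution holds back dimerisation through the vinyl group.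

Step 12
Reactants: 20 (5S)-5-[(1S,2E)-1-[(tert-butyldimethylsilyl)oxy]-3-iodo-2-methylprop-2-en-1-yl]-3-{2-[(1R)-2,6,6-trimethyl-4-oxocyclohex-2-en-1-yl]ethyl}furan-2(5H)-one
Product: 21 (5S)-5-[(1S,2E)-1-hydroxy-3-iodo-2-methylprop-2-en-1-yl]-3-{2-[(1R)-2,6,6-trimethyl-4-oxocyclohex-2-en-1-yl]ethyl}furan-2(5H)-one
Conditions: HF·pyridine, pyridine, THF, 0 °C → rt
Reagents that add atoms: none
Why: Buffered hydrogen fluoride cleaves the secondary silyl ether under non-basic conditions, so the base-sensitive gamma-(hydroxyalkyl)butenolide should neither epimerise at C11' nor eliminate prematurely (desilylation).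

Step 13
Reactants: 21 (5S)-5-[(1S,2E)-1-hydroxy-3-iodo-2-methylprop-2-en-1-yl]-3-{2-[(1R)-2,6,6-trimethyl-4-oxocyclohex-2-en-1-yl]ethyl}furan-2(5H)-one
Product: 23 (5Z)-5-[(2E)-3-iodo-2-methylprop-2-en-1-ylidene]-3-{2-[(1R)-2,6,6-trimethyl-4-oxocyclohex-2-en-1-yl]ethyl}furan-2(5H)-one, via allylic triflate 22 (not isolated)
Conditions: Tf2O, pyridine, CH2Cl2, −78 °C → rt
Reagents that add atoms: none
Why: Triflation of the C12' alcohol and pyridine-induced E2 loss of the acidic C11' hydrogen, which lies anti-periplanar to the triflate when C10' and C13' are anti, should convert the syn pair stereospecifically into the Z exocyclic alkene (anti-elimination through the triflate).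

**Iodoallyl phosphonate**

Step 14
Reactants: 10 (2E)-3-iodo-2-methylprop-2-en-1-ol
Product: 24 (1E)-3-bromo-1-iodo-2-methylprop-1-ene
Conditions: CBr4, PPh3, CH2Cl2, 0 °C
Reagents that add atoms: tetrabromomethane, BrC(Br)(Br)Br
Why: Appel bromination converts the primary allylic alcohol into the bromide by direct displacement of the oxyphosphonium group, without change of the vinyl iodide geometry.

Step 15
Reactants: 24 (1E)-3-bromo-1-iodo-2-methylprop-1-ene
Product: 25 diethyl [(2E)-3-iodo-2-methylprop-2-en-1-yl]phosphonate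
Conditions: P(OEt)3 (neat), 90 °C
Reagents that add atoms: triethyl phosphite, CCOP(OCC)OCC
Why: Michaelis–Arbuzov reaction of the phosphite at the primary allylic bromide gives the phosphonate, the vinyl iodide being inert to the phosphite.

**Epoxy pentaenyl stannane**

Step 16
Reactants: 26 (4R,6R)-actinol
Product: 27 (4R,6R)-4-[(tert-butyldimethylsilyl)oxy]-2,2,6-trimethylcyclohexan-1-one
Conditions: TBSCl, imidazole, DMF, rt
Reagents that add atoms: tert-butyldimethylsilyl chloride, CC(C)(C)[Si](C)(C)Cl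
Why: Silylation protects the secondary alcohol for the enolate and hydride chemistry that follows (silyl ether formation).

Step 17
Reactants: 27 (4R,6R)-4-[(tert-butyldimethylsilyl)oxy]-2,2,6-trimethylcyclohexan-1-one
Product: 29 (4R)-4-[(tert-butyldimethylsilyl)oxy]-2,6,6-trimethylcyclohex-1-en-1-yl trifluoromethanesulfonate, via lithium enolate 28 (not isolated)
Conditions: LiN(iPr)2, THF, −78 °C; PhNTf2, −78 °C → rt
Reagents that add atoms: N-phenylbis(trifluoromethanesulfonimide), O=S(=O)(N(c1ccccc1)S(=O)(=O)C(F)(F)F)C(F)(F)F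
Why: The ketone can enolise only toward the methyl-bearing carbon, so a single enolate forms and is triflated on oxygen, which erases that stereocenter and leaves the silyloxy-bearing center untouched (enol triflate formation).

Step 18
Reactants: 29 (4R)-4-[(tert-butyldimethylsilyl)oxy]-2,6,6-trimethylcyclohex-1-en-1-yl trifluoromethanesulfonate
Product: 30 methyl (4R)-4-[(tert-butyldimethylsilyl)oxy]-2,6,6-trimethylcyclohex-1-ene-1-carboxylate
Conditions: Pd(OAc)2 (5 mol %), PPh3 (10 mol %), CO (1 atm), MeOH, Et3N, DMF, 60 °C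
Reagents that add atoms: carbon monoxide, [C-]#[O+]; methanol, CO
Why: Oxidative addition, CO insertion and methanolysis of the acyl palladium complex convert the enol triflate into the cyclohexenecarboxylate (palladium-catalysed methoxycarbonylation).

Step 19
Reactants: 30 methyl (4R)-4-[(tert-butyldimethylsilyl)oxy]-2,6,6-trimethylcyclohex-1-ene-1-carboxylate
Product: 31 [(4R)-4-[(tert-butyldimethylsilyl)oxy]-2,6,6-trimethylcyclohex-1-en-1-yl]methanol
Conditions: iBu2AlH (DIBAL-H), CH2Cl2, −78 → 0 °C; aqueous Rochelle salt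
Reagents that add atoms: none
Why: The aluminium hydride reduces the conjugated ester in the 1,2-sense to the allylic alcohol (ester reduction).

Step 20
Reactants: 31 [(4R)-4-[(tert-butyldimethylsilyl)oxy]-2,6,6-trimethylcyclohex-1-en-1-yl]methanol
Product: 32 [(1R,4S,6R)-4-[(tert-butyldimethylsilyl)oxy]-2,2,6-trimethyl-7-oxabicyclo[4.1.0]heptan-1-yl]methanol
Conditions: Ti(OiPr)4 (0.2 equiv), D-(−)-diethyl tartrate (0.24 equiv), t-BuOOH (in decane), 4 Å MS, CH2Cl2, −20 °C
Reagents that add atoms: tert-butyl hydroperoxide, CC(C)(C)OO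
Why: In the Sharpless asymmetric epoxidation the titanium complex of D-(−)-diethyl tartrate should deliver oxygen to the face of the tetrasubstituted ring alkene anti to the silyloxy group, which sets both oxirane carbons in the configuration of the target.

Step 21
Reactants: 32 [(1R,4S,6R)-4-[(tert-butyldimethylsilyl)oxy]-2,2,6-trimethyl-7-oxabicyclo[4.1.0]heptan-1-yl]methanol
Product: 33 (1S,4S,6R)-4-[(tert-butyldimethylsilyl)oxy]-2,2,6-trimethyl-7-oxabicyclo[4.1.0]heptane-1-carbaldehyde
Conditions: (n-Pr4N)RuO4 (5 mol %), NMO, 4 Å MS, CH2Cl2, rt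
Reagents that add atoms: none
Why: Ley–Griffith oxidation with catalytic perruthenate and NMO gives the epoxy aldehyde under neutral conditions, and the aldehyde has no alpha hydrogen and cannot epimerise.

Step 22
Reactants: 33 (1S,4S,6R)-4-[(tert-butyldimethylsilyl)oxy]-2,2,6-trimethyl-7-oxabicyclo[4.1.0]heptane-1-carbaldehyde; 34 triethyl 3-methyl-4-phosphonocrotonate
Product: 36 ethyl (2E,4E)-5-[(1S,4S,6R)-4-[(tert-butyldimethylsilyl)oxy]-2,2,6-trimethyl-7-oxabicyclo[4.1.0]heptan-1-yl]-3-methylpenta-2,4-dienoate, via phosphonate anion 35 (not isolated)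
Conditions: 34, LiN(SiMe3)2, THF/DMPU, −78 °C; 33, −78 → 0 °C
Reagents that add atoms: none
Why: Horner–Wadsworth–Emmons olefination of the hindered aldehyde with the lithiated phosphonate should form the C7=C8 alkene with E geometry, the E C9=C10 isomer being expected to predominate and purified by chromatography.

Step 23
Reactants: 36 ethyl (2E,4E)-5-[(1S,4S,6R)-4-[(tert-butyldimethylsilyl)oxy]-2,2,6-trimethyl-7-oxabicyclo[4.1.0]heptan-1-yl]-3-methylpenta-2,4-dienoate
Product: 37 (2E,4E)-5-[(1S,4S,6R)-4-[(tert-butyldimethylsilyl)oxy]-2,2,6-trimethyl-7-oxabicyclo[4.1.0]heptan-1-yl]-3-methylpenta-2,4-dien-1-ol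
Conditions: iBu2AlH, CH2Cl2, −78 °C; aqueous Rochelle salt
Reagents that add atoms: none
Why: At low temperature the aluminium hydride reduces the dienoate to the allylic alcohol without opening the fully substituted oxirane (ester reduction).

Step 24
Reactants: 37 (2E,4E)-5-[(1S,4S,6R)-4-[(tert-butyldimethylsilyl)oxy]-2,2,6-trimethyl-7-oxabicyclo[4.1.0]heptan-1-yl]-3-methylpenta-2,4-dien-1-ol
Product: 38 (2E,4E)-5-[(1S,4S,6R)-4-[(tert-butyldimethylsilyl)oxy]-2,2,6-trimethyl-7-oxabicyclo[4.1.0]heptan-1-yl]-3-methylpenta-2,4-dienal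
Conditions: MnO2, CH2Cl2, rt
Reagents that add atoms: none
Why: Manganese dioxide oxidises the dienylic alcohol to the dienal under neutral conditions that spare the acid-sensitive vinyl oxirane (allylic alcohol oxidation).

Step 25
Reactants: 25 diethyl [(2E)-3-iodo-2-methylprop-2-en-1-yl]phosphonate; 38 (2E,4E)-5-[(1S,4S,6R)-4-[(tert-butyldimethylsilyl)oxy]-2,2,6-trimethyl-7-oxabicyclo[4.1.0]heptan-1-yl]-3-methylpenta-2,4-dienal
Product: 40 (1S,4S,6R)-4-[(tert-butyldimethylsilyl)oxy]-1-[(1E,3E,5E,7E)-8-iodo-3,7-dimethylocta-1,3,5,7-tetraen-1-yl]-2,2,6-trimethyl-7-oxabicyclo[4.1.0]heptane, via phosphonate anion 39 (not isolated)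
Conditions: 25, LiN(SiMe3)2, THF, −78 °C; 38, −78 → 0 °C
Reagents that add atoms: none
Why: Horner–Wadsworth–Emmons olefination with the lithiated allylic phosphonate should form the C11=C12 alkene with the E preference of allyl-stabilised phosphonate anions and carries the C14 iodide into the chain.

Step 26
Reactants: 40 (1S,4S,6R)-4-[(tert-butyldimethylsilyl)oxy]-1-[(1E,3E,5E,7E)-8-iodo-3,7-dimethylocta-1,3,5,7-tetraen-1-yl]-2,2,6-trimethyl-7-oxabicyclo[4.1.0]heptane
Product: 41 (1R,3S,6S)-6-[(1E,3E,5E,7E)-8-iodo-3,7-dimethylocta-1,3,5,7-tetraen-1-yl]-1,5,5-trimethyl-7-oxabicyclo[4.1.0]heptan-3-ol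
Conditions: Bu4NF, THF, 0 °C → rt
Reagents that add atoms: none
Why: Fluoride-mediated desilylation frees the C3 hydroxyl at a stage where no base-sensitive group is present and avoids the acid that would rearrange the vinyl oxirane.

Step 27
Reactants: 41 (1R,3S,6S)-6-[(1E,3E,5E,7E)-8-iodo-3,7-dimethylocta-1,3,5,7-tetraen-1-yl]-1,5,5-trimethyl-7-oxabicyclo[4.1.0]heptan-3-ol; 42 (E)-1,2-bis(tributylstannyl)ethene
Product: 43 (1R,3S,6S)-6-[(1E,3E,5E,7E,9E)-3,7-dimethyl-10-(tributylstannyl)deca-1,3,5,7,9-pentaen-1-yl]-1,5,5-trimethyl-7-oxabicyclo[4.1.0]heptan-3-ol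
Conditions: 42 (4 equiv), PdCl2(MeCN)2 (5 mol %), iPr2NEt, DMF, rt, dark
Reagents that add atoms: none
Why: Stille coupling of the vinyl iodide with an excess of the bis-stannane transfers one stannylvinyl group with retention at both alkene ends, the excess holding back double coupling, and the fully substituted vinyl oxirane is too hindered to be ionised by zerovalent palladium.

**Final coupling**

Step 28
Reactants: 23 (5Z)-5-[(2E)-3-iodo-2-methylprop-2-en-1-ylidene]-3-{2-[(1R)-2,6,6-trimethyl-4-oxocyclohex-2-en-1-yl]ethyl}furan-2(5H)-one; 43 (1R,3S,6S)-6-[(1E,3E,5E,7E,9E)-3,7-dimethyl-10-(tributylstannyl)deca-1,3,5,7,9-pentaen-1-yl]-1,5,5-trimethyl-7-oxabicyclo[4.1.0]heptan-3-ol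
Product: 44 CNP0251552.1
Conditions: Pd2(dba)3 (5 mol %), AsPh3 (40 mol %), DMF, rt, dark
Reagents that add atoms: none
Why: Stille coupling with the weakly bound arsine ligand should join C14' to C15' at room temperature with retention of both alkene geometries and tolerate the free hydroxyl, the oxirane and the ylidenebutenolide.

**Compound list**
1 | (R)-alpha-ionone | CC1=CCCC(C)(C)[C@H]1/C=C/C(C)=O | starting material
2 | 4-[(1R)-2,6,6-trimethylcyclohex-2-en-1-yl]butan-2-one | CC1=CCCC(C)(C)[C@H]1CCC(C)=O | intermediate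
3 | lithium 4-[(1R)-2,6,6-trimethylcyclohex-2-en-1-yl]but-1-en-2-olate | CC1=CCCC(C)(C)[C@H]1CCC(=C)[O-].[Li+] | intermediate
4 | 4-[(1R)-2,6,6-trimethylcyclohex-2-en-1-yl]but-1-en-2-yl trifluoromethanesulfonate | CC1=CCCC(C)(C)[C@H]1CCC(=C)OS(=O)(=O)C(F)(F)F | intermediate
5 | 4-[(1R)-2,6,6-trimethyl-4-oxocyclohex-2-en-1-yl]but-1-en-2-yl trifluoromethanesulfonate | CC1=CC(=O)CC(C)(C)[C@H]1CCC(=C)OS(=O)(=O)C(F)(F)F | intermediate
6 | acetic 2-methylidene-4-[(1R)-2,6,6-trimethyl-4-oxocyclohex-2-en-1-yl]butanoic anhydride | CC1=CC(=O)CC(C)(C)[C@H]1CCC(=C)C(=O)OC(C)=O | intermediate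
7 | 2-methylidene-4-[(1R)-2,6,6-trimethyl-4-oxocyclohex-2-en-1-yl]butanoic acid | CC1=CC(=O)CC(C)(C)[C@H]1CCC(=C)C(=O)O | intermediate
8 | prop-2-yn-1-ol | C#CCO | starting material
9 | dimethylaluminium (2E)-3-(dimethylalumanyl)-2-methylprop-2-en-1-olate | C[Al](C)OC/C(C)=C/[Al](C)C | intermediate
10 | (2E)-3-iodo-2-methylprop-2-en-1-ol | OC/C(C)=C/I | intermediate
11 | (2E)-3-iodo-2-methylprop-2-enal | O=C/C(C)=C/I | intermediate
12 | allyl 4-methoxybenzyl ether | C=CCOCc1ccc(OC)cc1 | starting material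
13 | [(2Z)-3-[(4-methoxybenzyl)oxy]prop-2-en-1-yl]lithium | [Li]C/C=C\OCc1ccc(OC)cc1 | intermediate
14 | [(2Z)-3-[(4-methoxybenzyl)oxy]prop-2-en-1-yl]diisopinocampheylborane (isopinocampheyl groups from (−)-alpha-pinene) | COc1ccc(CO/C=C\CB([C@H]2C[C@H]3C[C@@H]([C@@H]2C)C3(C)C)[C@H]2C[C@H]3C[C@@H]([C@@H]2C)C3(C)C)cc1 | intermediate
15 | diisopinocampheylborinic ester of 16 | C=C[C@H](OCc1ccc(OC)cc1)[C@@H](OB([C@H]1C[C@H]2C[C@@H]([C@@H]1C)C2(C)C)[C@H]1C[C@H]2C[C@@H]([C@@H]1C)C2(C)C)/C(C)=C/I | intermediate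
16 | (1E,3S,4S)-1-iodo-4-[(4-methoxybenzyl)oxy]-2-methylhexa-1,5-dien-3-ol | C=C[C@H](OCc1ccc(OC)cc1)[C@@H](O)/C(C)=C/I | intermediate
17 | tert-butyl{[(1E,3S,4S)-1-iodo-4-[(4-methoxybenzyl)oxy]-2-methylhexa-1,5-dien-3-yl]oxy}dimethylsilane | C=C[C@H](OCc1ccc(OC)cc1)[C@@H](O[Si](C)(C)C(C)(C)C)/C(C)=C/I | intermediate
18 | (3S,4S,5E)-4-[(tert-butyldimethylsilyl)oxy]-6-iodo-5-methylhexa-1,5-dien-3-ol | C=C[C@H](O)[C@@H](O[Si](C)(C)C(C)(C)C)/C(C)=C/I | intermediate
19 | (3S,4S,5E)-4-[(tert-butyldimethylsilyl)oxy]-6-iodo-5-methylhexa-1,5-dien-3-yl 2-methylidene-4-[(1R)-2,6,6-trimethyl-4-oxocyclohex-2-en-1-yl]butanoate | CC1=CC(=O)CC(C)(C)[C@H]1CCC(=C)C(=O)O[C@@H](C=C)[C@@H](O[Si](C)(C)C(C)(C)C)/C(C)=C/I | intermediate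
20 | (5S)-5-[(1S,2E)-1-[(tert-butyldimethylsilyl)oxy]-3-iodo-2-methylprop-2-en-1-yl]-3-{2-[(1R)-2,6,6-trimethyl-4-oxocyclohex-2-en-1-yl]ethyl}furan-2(5H)-one | CC1=CC(=O)CC(C)(C)[C@H]1CCC1=C[C@@H]([C@@H](O[Si](C)(C)C(C)(C)C)/C(C)=C/I)OC1=O | intermediate
21 | (5S)-5-[(1S,2E)-1-hydroxy-3-iodo-2-methylprop-2-en-1-yl]-3-{2-[(1R)-2,6,6-trimethyl-4-oxocyclohex-2-en-1-yl]ethyl}furan-2(5H)-one | CC1=CC(=O)CC(C)(C)[C@H]1CCC1=C[C@@H]([C@@H](O)/C(C)=C/I)OC1=O | intermediate
22 | trifluoromethanesulfonate of 21 at the C12' oxygen | CC1=CC(=O)CC(C)(C)[C@H]1CCC1=C[C@@H]([C@@H](OS(=O)(=O)C(F)(F)F)/C(C)=C/I)OC1=O | intermediate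
23 | (5Z)-5-[(2E)-3-iodo-2-methylprop-2-en-1-ylidene]-3-{2-[(1R)-2,6,6-trimethyl-4-oxocyclohex-2-en-1-yl]ethyl}furan-2(5H)-one | CC1=CC(=O)CC(C)(C)[C@H]1CCC1=C/C(=C/C(C)=C/I)OC1=O | intermediate
24 | (1E)-3-bromo-1-iodo-2-methylprop-1-ene | BrC/C(C)=C/I | intermediate
25 | diethyl [(2E)-3-iodo-2-methylprop-2-en-1-yl]phosphonate | CCOP(=O)(OCC)C/C(C)=C/I | intermediate
26 | (4R,6R)-actinol, (4R,6R)-4-hydroxy-2,2,6-trimethylcyclohexan-1-one | C[C@@H]1C[C@@H](O)CC(C)(C)C1=O | starting material
27 | (4R,6R)-4-[(tert-butyldimethylsilyl)oxy]-2,2,6-trimethylcyclohexan-1-one | C[C@@H]1C[C@@H](O[Si](C)(C)C(C)(C)C)CC(C)(C)C1=O | intermediate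
28 | lithium (4R)-4-[(tert-butyldimethylsilyl)oxy]-2,6,6-trimethylcyclohex-1-en-1-olate | CC1=C([O-])C(C)(C)C[C@H](O[Si](C)(C)C(C)(C)C)C1.[Li+] | intermediate
29 | (4R)-4-[(tert-butyldimethylsilyl)oxy]-2,6,6-trimethylcyclohex-1-en-1-yl trifluoromethanesulfonate | CC1=C(OS(=O)(=O)C(F)(F)F)C(C)(C)C[C@H](O[Si](C)(C)C(C)(C)C)C1 | intermediate
30 | methyl (4R)-4-[(tert-butyldimethylsilyl)oxy]-2,6,6-trimethylcyclohex-1-ene-1-carboxylate | CC1=C(C(=O)OC)C(C)(C)C[C@H](O[Si](C)(C)C(C)(C)C)C1 | intermediate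
31 | [(4R)-4-[(tert-butyldimethylsilyl)oxy]-2,6,6-trimethylcyclohex-1-en-1-yl]methanol | CC1=C(CO)C(C)(C)C[C@H](O[Si](C)(C)C(C)(C)C)C1 | intermediate
32 | [(1R,4S,6R)-4-[(tert-butyldimethylsilyl)oxy]-2,2,6-trimethyl-7-oxabicyclo[4.1.0]heptan-1-yl]methanol (oxirane anti to the silyloxy group) | OC[C@@]12O[C@]1(C)C[C@@H](O[Si](C)(C)C(C)(C)C)CC2(C)C | intermediate
33 | (1S,4S,6R)-4-[(tert-butyldimethylsilyl)oxy]-2,2,6-trimethyl-7-oxabicyclo[4.1.0]heptane-1-carbaldehyde | O=C[C@@]12O[C@]1(C)C[C@@H](O[Si](C)(C)C(C)(C)C)CC2(C)C | intermediate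
34 | triethyl 3-methyl-4-phosphonocrotonate, ethyl (2E)-4-(diethoxyphosphoryl)-3-methylbut-2-enoate (sold as an E/Z mixture, drawn E) | CCOC(=O)/C=C(\C)CP(=O)(OCC)OCC | starting material
35 | lithium salt of the C4 carbanion of 34 | [Li+].CCOC(=O)C=C(C)[CH-]P(=O)(OCC)OCC | intermediate
36 | ethyl (2E,4E)-5-[(1S,4S,6R)-4-[(tert-butyldimethylsilyl)oxy]-2,2,6-trimethyl-7-oxabicyclo[4.1.0]heptan-1-yl]-3-methylpenta-2,4-dienoate | CCOC(=O)/C=C(C)/C=C/[C@@]12O[C@]1(C)C[C@@H](O[Si](C)(C)C(C)(C)C)CC2(C)C | intermediate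
37 | (2E,4E)-5-[(1S,4S,6R)-4-[(tert-butyldimethylsilyl)oxy]-2,2,6-trimethyl-7-oxabicyclo[4.1.0]heptan-1-yl]-3-methylpenta-2,4-dien-1-ol | OC/C=C(C)/C=C/[C@@]12O[C@]1(C)C[C@@H](O[Si](C)(C)C(C)(C)C)CC2(C)C | intermediate
38 | (2E,4E)-5-[(1S,4S,6R)-4-[(tert-butyldimethylsilyl)oxy]-2,2,6-trimethyl-7-oxabicyclo[4.1.0]heptan-1-yl]-3-methylpenta-2,4-dienal | O=C/C=C(C)/C=C/[C@@]12O[C@]1(C)C[C@@H](O[Si](C)(C)C(C)(C)C)CC2(C)C | intermediate
39 | lithium salt of the C1 carbanion of 25 | [Li+].CCOP(=O)(OCC)[CH-]/C(C)=C/I | intermediate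
40 | (1S,4S,6R)-4-[(tert-butyldimethylsilyl)oxy]-1-[(1E,3E,5E,7E)-8-iodo-3,7-dimethylocta-1,3,5,7-tetraen-1-yl]-2,2,6-trimethyl-7-oxabicyclo[4.1.0]heptane | I/C=C(C)/C=C/C=C(C)/C=C/[C@@]12O[C@]1(C)C[C@@H](O[Si](C)(C)C(C)(C)C)CC2(C)C | intermediate
41 | (1R,3S,6S)-6-[(1E,3E,5E,7E)-8-iodo-3,7-dimethylocta-1,3,5,7-tetraen-1-yl]-1,5,5-trimethyl-7-oxabicyclo[4.1.0]heptan-3-ol | I/C=C(C)/C=C/C=C(C)/C=C/[C@@]12O[C@]1(C)C[C@@H](O)CC2(C)C | intermediate
42 | (E)-1,2-bis(tributylstannyl)ethene | CCCC[Sn](CCCC)(CCCC)/C=C/[Sn](CCCC)(CCCC)CCCC | starting material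
43 | (1R,3S,6S)-6-[(1E,3E,5E,7E,9E)-3,7-dimethyl-10-(tributylstannyl)deca-1,3,5,7,9-pentaen-1-yl]-1,5,5-trimethyl-7-oxabicyclo[4.1.0]heptan-3-ol | CCCC[Sn](CCCC)(CCCC)/C=C/C=C(C)/C=C/C=C(C)/C=C/[C@@]12O[C@]1(C)C[C@@H](O)CC2(C)C | intermediate
44 | CNP0251552.1, (5Z)-5-[(2E,4E,6E,8E,10E,12E)-13-[(1S,4S,6R)-4-hydroxy-2,2,6-trimethyl-7-oxabicyclo[4.1.0]heptan-1-yl]-2,7,11-trimethyltrideca-2,4,6,8,10,12-hexaen-1-ylidene]-3-{2-[(1R)-2,6,6-trimethyl-4-oxocyclohex-2-en-1-yl]ethyl}furan-2(5H)-one | CC1=CC(=O)CC(C)(C)[C@H]1CCC1=C/C(=C/C(C)=C/C=C/C=C(C)/C=C/C=C(C)/C=C/[C@@]23O[C@]2(C)C[C@@H](O)CC3(C)C)OC1=O | target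

**Step count and risks**
Total: 28 steps. Longest linear sequence: 13 steps (26 to 44, steps 16 to 28).

Steps most likely to fail:

Step 11. Ring closure onto the hindered, electron-poor 1,1-disubstituted acrylate may be slow, so that intermolecular metathesis of the vinyl groups and catalyst decay win. The fallback makes the C11'–C12' bond by a vinylogous Mukaiyama aldol addition instead of the allylboration. Acid 7 would be esterified with allyl alcohol (DCC, DMAP) to the allyl ester F1, which has no branched allylic carbon and should close with the same ruthenium catalyst to the gamma-unsubstituted butenolide F2. Silylation with one equivalent of TBSOTf and Et3N (CH2Cl2, 0 °C) would give the 2-silyloxyfuran F3, and its BF3·OEt2-mediated addition to iodoenal 11 at −78 °C, which is expected to favour the syn adducts, would give 21 together with its (11'R,12'R) syn diastereomer F4. This fallback sets out from 7 and 11 and comes back at 21; 21 and F4 both give 23 in step 13.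

Step 13. The allylic triflate may ionise before the anti-periplanar proton loss, which would scramble the alkene geometry or allow allylic substitution by pyridine. The fallback gives up stereospecific elimination for thermodynamic control. Alcohol 21 would be acetylated (Ac2O, pyridine, DMAP) to the acetate F5 and eliminated by an E1cB path through the furanolate (DBU, CH2Cl2, 0 °C) to a mixture of 23 and its (11'E) isomer F6. The mixture would then be equilibrated with a trace of iodine in benzene under room light toward the less strained Z isomer. This fallback sets out from 21 and comes back at 23.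

Step 28. The electron-rich pentaenylstannane may be lost to protodestannylation or homocoupling, and the polyene may isomerise during a slow coupling. The fallback reverses the polarity of the coupling. Iodide 23 would be coupled with an excess of bis-stannane 42 (PdCl2(MeCN)2, DMF, rt) to the butenolide dienylstannane F7, and F7 would be joined to the tetraenyl iodide 41 under the conditions of step 28. This fallback sets out from 23 and 41 and comes back at 44.

Further compounds
F1 | step 11 | prop-2-en-1-yl 2-methylidene-4-[(1R)-2,6,6-trimethyl-4-oxocyclohex-2-en-1-yl]butanoate | CC1=CC(=O)CC(C)(C)[C@H]1CCC(=C)C(=O)OCC=C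
F2 | step 11 | 3-{2-[(1R)-2,6,6-trimethyl-4-oxocyclohex-2-en-1-yl]ethyl}furan-2(5H)-one | CC1=CC(=O)CC(C)(C)[C@H]1CCC1=CCOC1=O
F3 | step 11 | (4R)-4-(2-{2-[(tert-butyldimethylsilyl)oxy]furan-3-yl}ethyl)-3,5,5-trimethylcyclohex-2-en-1-one | CC1=CC(=O)CC(C)(C)[C@H]1CCc1ccoc1O[Si](C)(C)C(C)(C)C
F4 | step 11 | (5R)-5-[(1R,2E)-1-hydroxy-3-iodo-2-methylprop-2-en-1-yl]-3-{2-[(1R)-2,6,6-trimethyl-4-oxocyclohex-2-en-1-yl]ethyl}furan-2(5H)-one | CC1=CC(=O)CC(C)(C)[C@H]1CCC1=C[C@H]([C@H](O)/C(C)=C/I)OC1=O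
F5 | step 13 | acetate of 21 at the C12' oxygen | CC1=CC(=O)CC(C)(C)[C@H]1CCC1=C[C@@H]([C@@H](OC(C)=O)/C(C)=C/I)OC1=O
F6 | step 13 | (5E)-5-[(2E)-3-iodo-2-methylprop-2-en-1-ylidene]-3-{2-[(1R)-2,6,6-trimethyl-4-oxocyclohex-2-en-1-yl]ethyl}furan-2(5H)-one | CC1=CC(=O)CC(C)(C)[C@H]1CCC1=C/C(=C\C(C)=C\I)OC1=O
F7 | step 28 | (5Z)-5-[(2E,4E)-2-methyl-5-(tributylstannyl)penta-2,4-dien-1-ylidene]-3-{2-[(1R)-2,6,6-trimethyl-4-oxocyclohex-2-en-1-yl]ethyl}furan-2(5H)-one | CC1=CC(=O)CC(C)(C)[C@H]1CCC1=C/C(=C/C(C)=C/C=C/[Sn](CCCC)(CCCC)CCCC)OC1=O
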